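## The problem

Compound 14, 8-(3,4-dimethoxyphenyl)-2,6-dimethoxynaphthalene-1,4-dione, is an achiral 1,4-naphthoquinone. No stereocentre has to be set, and the C8–aryl axis carries too little ortho substitution to be configurationally stable, so every difficulty is regiochemical. On the benzo ring the methoxy group at C6 must lie meta to the aryl group at C8, with C5 and C7 unsubstituted. On the quinone ring the methoxy group must sit at C2, next to the C1 carbonyl that is peri to the aryl group, and not at C3. The 2-methoxyquinone is a vinylogous ester that adds and exchanges nucleophiles, is easily reduced and does not tolerate strong base, so it should appear last. Unmasking it by oxidation of a polymethoxynaphthalene would have to compete with the electron-rich dimethoxyphenyl ring. The enabling feature is that the six benzo-ring carbons fall into three two-carbon units, C4a–C5, C6–C7 and C8–C8a, each an alkyne in retrospect, and that the chain C1–C2–C3–C4 links C8a to C4a and so tethers the third unit to the first. One cyclotrimerization can then close the benzo ring and the quinone-ring carbocycle together. If C2 enters as a dimethyl ketal and C3 as CH2, every carbon already has its final oxidation level, and loss of methanol across C2–C3 reveals the quinone. What remains is the orientation of the free C6–C7 alkyne, and the making of an unsymmetrical diynedione that holds a terminal ynone beside an enolisable β-keto ketal.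

## Retrosynthesis

**From 14 to 13.** No carbon–carbon bond is cut. Adding a methoxy group and a hydrogen across C2=C3 turns methoxyquinone 14 into the C2 dimethyl ketal 13, in which the quinone is masked as two ordinary aryl ketones. Compared with oxidising a polymethoxynaphthalene at the end, this keeps every carbon at its final oxidation level and keeps the dimethoxyphenyl ring out of any oxidation. In the forward direction only C3 has enolisable hydrogen and only C2 has a leaving group, so base-promoted elimination can give only the C2 methoxy enone.

**From 13 to 11 by way of 12.** The C6–O bond is traced back to a C6–B bond: methyl ether 13 from phenol 12, and 12 from pinacol boronate 11. Carrying the C6 oxygen through the ring synthesis on a simple ynol ether would save a step. However, a donor-substituted alkyne is polarised so that its unsubstituted carbon seeks the electrophilic metallacycle carbon, which on steric grounds is C5, and the oxygen would then end at C7. A boryl group is large and barely polarising, so the orientation can rest on sterics alone, and two routine operations turn it into the ether. The forward steps must oxidise the C–B bond without base, because 11 and 12 already contain the base-labile β-keto ketal.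

**From 11 to 9 and 10.** Three bonds, C4a–C8a, C5–C6 and C7–C8, are cut in one [2+2+2] retron. This opens both carbocycles and leaves the acyclic diynedione 9 and the commercial alkynylboronate 10. A Diels–Alder cut on a preformed quinone, or closure of the quinone ring onto a preformed arene, would each need a ring that already holds the 1,2,3,5 substitution pattern, which is the real problem. Here that pattern comes from the order of atoms in an open chain. The forward reaction must favour cross-cycloaddition over self-condensation of 9 and must place boron at C6.

**From 9 to 7 by way of 8.** The C4–C4a bond is cut and both ynone carbonyls are taken back to carbinols: 9 from diol 8 by oxidation, and 8 from lactol 7 and an ethynyl Grignard reagent. A second ynone cannot be made by acyl substitution while the first is present, because an ynone is a better electrophile than any ester or amide. Keeping C1 at the carbinol level until the end removes this conflict. The lactol serves both as the protected C1 hydroxyl group and as the aldehyde equivalent at C4. The price is two carbinol centres of no consequence and a final double oxidation that must tolerate a terminal ynone.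

**From 7 to 3 and 4 by way of 6.** Lactol 7 is the reduced form of keto ester 6. In 6 the C1–C8a bond is cut to lithium acetylide 5, made from alkyne 4, and diester 3. The two esters of 3 differ by position. The one on the ketal carbon is inductively activated and forms a persistent tetrahedral adduct at low temperature. The one on the CH2 group is an ordinary ester that lithium acetylides leave alone under those conditions. This cut fixes the aryl-bearing alkyne next to the ketal, which is what places the methoxy group of 14 at C2. The forward reaction needs exactly one addition and no enolisation of C3.

**From 3 to 1.** Both C2–O bonds of the ketal are cut, leading by way of enol ether 2 to the symmetrical alkyne 1 and the solvent alcohol. Ketalising an oxaloacetate would stop at the enol ether. Double conjugate addition under alkoxide catalysis gives the ketal at C2 and the CH2 group at C3 in one operation from a bulk chemical.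

## Roads not taken

**Alternative 1:** The cut is in the dimethoxyphenyl ring, at C1'–C2' and C5'–C6'. Forward, the peri-alkynyl naphthalene A2 and diene A3 would combine in a cobalt-catalysed [4+2] cycloaddition (CoBr2(dppe), Zn, ZnI2) to give cyclohexa-1,4-diene A1. Dehydrogenation of the new ring and oxidative demethylation of the naphthalene to the quinone would follow.
- Merits: the cycloaddition is neutral and mild, A3 is symmetrical so no orientation has to be controlled, and the aryl ring is attached late.
- Weak points: the key step is spent on the one ring that can be bought (compound 4 already contains it). The tetraoxygenated, peri-substituted naphthalene A2, which is the real difficulty, is left to a separate multi-step synthesis. A1 is a bis(enol ether) that hydrolyses or isomerises with traces of acid. The end game needs two oxidations beside the electron-rich dimethoxyphenyl ring, and the second must also choose the 1,4- over the 1,2-quinone.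
- Comparison: its key step is safer than the cyclotrimerization chosen here, since it raises no regiochemical question. Against that, the chosen plan creates the whole naphthoquinone core from acyclic material in one step and needs no oxidation after the ring synthesis other than the mild C–B oxidation.

**Alternative 2:** The cuts are C2–C3 and C1–C8a of the quinone ring. Forward, the sodium enolate of bromoaryl methyl ketone A5 is acylated by oxalate diester A6. Bromine–lithium exchange with tBuLi then lets C8a attack the remaining ester to give hydroxyquinone A4, which is O-methylated to the target.
- Merits: the end game is the shortest. All benzo-ring positions are fixed in A5 and cannot scramble. The C2 oxygen is placed unambiguously, and the chemistry is classical.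
- Weak points: A5 is a benzene with three contiguous substituents (acetyl, bromine, aryl) among four. Making it, by bromination between two groups or by selective coupling of a dihalide, is the same substitution problem moved into arene chemistry and takes several steps. In the key step an alkyllithium must exchange a hindered bromide faster than it attacks an ester and a dicarbonyl enolate in the same molecule. The doubly ortho-flanked aryllithium must then add to an ester deactivated by conjugation with the enolate. The final methylation of a 2-hydroxy-1,4-naphthoquinone can also give the 4-methoxy-1,2-quinone.
- Comparison: in regiochemical certainty this road is better than the chosen one, and with A5 in hand it would also be shorter. The chosen plan sets against this that its benzo-ring pattern comes from the commercial alkynes 4 and 10 in open-chain order, and that the quinone is never exposed to an organolithium.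

**Alternative 3:** The cut is C6–C7. Forward, siloxyalkyne A8 is protonated at C5 by HNTf2 (or activated by AgNTf2). The ketenium carbon C6 is attacked by the CH2 terminus of the 1,1-diarylethylene on C8a, and the 6-endo closure gives silyloxynaphthalene A7.
- Merits: the closure is intramolecular, so the positions of the C6 oxygen and the C8 aryl group are not in doubt. The step is atom-economical and catalytic in acid.
- Weak points: A8 is a fully elaborated benzene with an acid-labile siloxyalkyne ortho to a diarylethylene, and it needs a long sequence. The strong acid may instead protonate the electron-rich alkene, or let the dimethoxyphenyl ring attack the ketenium ion. After the key step the silyl ether must be exchanged for methyl and the trimethoxy ring oxidised to the quinone, again beside the dimethoxyphenyl ring and with the 1,4- versus 1,2-quinone choice.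
- Comparison: its regiocontrol is intrinsically better than that of any intermolecular cyclotrimerization. The chosen plan sets against this the steric bias of boryl alkyne 10 and a sterically governed C–H borylation as reserve. It also closes two rings instead of one and needs no late arene oxidation.

Key step: step 6

Assumption: compounds 7 and 8 are carried as racemic mixtures of diastereomers, since their carbinol centres are destroyed in step 5; compounds 4 and 10 are purchased; the locants C1–C8a of the naphthoquinone are used for the corresponding atoms of all intermediates.

## Route

Step 1
Reactants: 1 dimethyl but-2-ynedioate (dimethyl acetylenedicarboxylate)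
Product: 3 dimethyl 2,2-dimethoxybutanedioate, via methoxybutenedioate diester 2 (not isolated)
Conditions: NaOMe (0.2 equiv), MeOH, 0 °C to 40 °C; AcOH
Reagents that add atoms: methanol, CO
Why: Double oxa-Michael addition of methanol to the ynedioate under alkoxide catalysis: the first addition gives enol ether 2, and methoxide then adds to its methoxy-bearing carbon, which is the β-carbon of the second acrylate unit, so the ketal forms at one carbon and a CH2 group at the other. This is the classical alkoxide addition to acetylenedicarboxylic esters.

Step 2
Reactants: 3 dimethyl 2,2-dimethoxybutanedioate; 4 4-ethynyl-1,2-dimethoxybenzene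
Product: 6 methyl 6-(3,4-dimethoxyphenyl)-3,3-dimethoxy-4-oxohex-5-ynoate, via lithium acetylide 5 (not isolated)
Conditions: 4, n-BuLi (1.0 equiv), THF, −78 °C; cannulate into 3 (1.2 equiv), THF, −78 °C; AcOH, −78 °C
Reagents that add atoms: none
Why: Acyl substitution of an ester by a lithium acetylide: the ester on the ketal carbon is inductively activated by two α-oxygens and gives a tetrahedral lithium alkoxide that persists at −78 °C, as with dialkoxyacetates and oxalates, whereas the CH2-bound ester is an ordinary ester that lithium acetylides do not attack at this temperature without a Lewis acid. Inverse addition and a cold acidic quench keep a second acetylide from meeting the ynone, and the weakly basic acetylide should not enolise C3.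

Step 3
Reactants: 6 methyl 6-(3,4-dimethoxyphenyl)-3,3-dimethoxy-4-oxohex-5-ynoate
Product: 7 5-[(3,4-dimethoxyphenyl)ethynyl]-4,4-dimethoxyoxolan-2-ol (lactol, racemic mixture of diastereomers)
Conditions: iBu2AlH (2.5 equiv), CH2Cl2, −78 °C; aq. KNaC4H4O6 (potassium sodium tartrate)
Reagents that add atoms: none
Why: Hydride reduction with iBu2AlH: 1,2-reduction of the ynone gives the propargylic aluminium alkoxide, and partial reduction of the ester gives an aluminium hemiacetal that is stable at −78 °C, so work-up releases the γ-hydroxy aldehyde as its five-membered lactol (ester to lactol reduction). The carbinol and anomeric centres form without control, which is immaterial because both are oxidised away in step 5.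

Step 4
Reactants: 7 5-[(3,4-dimethoxyphenyl)ethynyl]-4,4-dimethoxyoxolan-2-ol
Product: 8 1-(3,4-dimethoxyphenyl)-4,4-dimethoxyocta-1,7-diyne-3,6-diol (racemic mixture of diastereomers)
Conditions: HC≡CMgBr (4 equiv), THF, 0 °C to rt; H2O quench, pH 7 buffer
Reagents that add atoms: ethynylmagnesium bromide, C#C[Mg]Br
Why: Grignard addition to a lactol through its open hydroxy aldehyde form: the first equivalent deprotonates the lactol, the magnesium alkoxide opens, and the alkynyl Grignard reagent adds to the aldehyde. The new carbinol centre is not controlled and is erased in step 5.

Step 5
Reactants: 8 1-(3,4-dimethoxyphenyl)-4,4-dimethoxyocta-1,7-diyne-3,6-diol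
Product: 9 1-(3,4-dimethoxyphenyl)-4,4-dimethoxyocta-1,7-diyne-3,6-dione
Conditions: Dess–Martin periodinane (3 equiv), NaHCO3, CH2Cl2, 0 °C to rt; used without delay
Reagents that add atoms: none
Why: Dess–Martin oxidation of both secondary propargylic alcohols to ynones. The buffered, non-aqueous conditions spare the ketal and the terminal ynone, and any cyclic hemiketal formed from the half-oxidised intermediate stays in equilibrium with the open hydroxy ketone, which is oxidised further.

Step 6
Reactants: 9 1-(3,4-dimethoxyphenyl)-4,4-dimethoxyocta-1,7-diyne-3,6-dione; 10 2-ethynyl-4,4,5,5-tetramethyl-1,3,2-dioxaborolane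
Product: 11 8-(3,4-dimethoxyphenyl)-2,2-dimethoxy-6-(4,4,5,5-tetramethyl-1,3,2-dioxaborolan-2-yl)-2,3-dihydronaphthalene-1,4-dione
Conditions: Cp*RuCl(cod) (10 mol %), 10 (3 equiv), slow addition of 9, ClCH2CH2Cl, rt, Ar
Reagents that add atoms: none
Why: The cod ligand is displaced and the two ynone alkynes of 9 couple oxidatively on the divalent ruthenium centre to give a bicyclic ruthenacyclopentatriene, which closes the quinone-ring carbocycle through C4a–C8a; alkyne 10 then coordinates, adds at the less hindered Ru–C5 carbon to form C5–C6, and reductive elimination forms C7–C8, closes the benzo ring and returns divalent ruthenium. The closest known reaction type is the Cp*RuCl(cod)-catalysed [2+2+2] cycloaddition of 1,7-diyne-3,6-diones such as 1,2-bis(propioloyl)arenes with monoalkynes to anthraquinones, together with the same catalyst's cycloaddition of α,ω-diynes with ethynylboronates to arylboronates. The six-membered carbocycle closes by metal-templated coupling of the tethered alkynes, helped by the quaternary ketal carbon in the four-atom tether, and the benzo ring closes by insertion and reductive elimination within the metallacycle. No stereocentre is formed. Two selectivities are needed: cross- over self-cycloaddition, secured by slow addition of 9 to an excess of 10, which is too hindered to trimerise readily on its own, and orientation of 10, whose boron-bearing carbon must bond to the unsubstituted terminus C5 so that boron ends at C6, meta to the aryl group. This is the sense that unsymmetrical diynes with one substituted terminus are known to show with this catalyst, because the bulky boryl group then stays away from both the Cp* ligand and the C8 aryl group, and the boronate, unlike a donor-substituted alkyne, carries no polarisation that works against it.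

Step 7
Reactants: 11 8-(3,4-dimethoxyphenyl)-2,2-dimethoxy-6-(4,4,5,5-tetramethyl-1,3,2-dioxaborolan-2-yl)-2,3-dihydronaphthalene-1,4-dione
Product: 12 8-(3,4-dimethoxyphenyl)-6-hydroxy-2,2-dimethoxy-2,3-dihydronaphthalene-1,4-dione
Conditions: Oxone (2KHSO5·KHSO4·K2SO4), acetone/H2O, 0 °C, short reaction time
Reagents that add atoms: potassium peroxymonosulfate (KHSO5, the oxidant in Oxone), [K+].[O-]S(=O)(=O)OO
Why: Oxidation of the aryl C–B bond by peroxymonosulfate: the peroxide adds to boron, the aryl group migrates from boron to oxygen and the borate ester hydrolyses to the phenol (ipso-hydroxylation of an arylboronate). The medium is slightly acidic, so the base-labile β-keto ketal is not enolised.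

Step 8
Reactants: 12 8-(3,4-dimethoxyphenyl)-6-hydroxy-2,2-dimethoxy-2,3-dihydronaphthalene-1,4-dione
Product: 14 8-(3,4-dimethoxyphenyl)-2,6-dimethoxynaphthalene-1,4-dione (CNP0128574.0), via trimethoxy ketal 13 (not isolated)
Conditions: MeI, K2CO3, acetone, rt; evaporate; DBU, CH2Cl2, 0 °C to rt
Reagents that add atoms: iodomethane, CI
Why: Williamson O-methylation of the phenol, which is acidic because it is para to the C1 acyl group, gives 13; after removal of excess MeI, DBU enolises C3 and methoxide leaves from C2 (E1cB β-elimination) to give the 2-methoxy-1,4-naphthoquinone. Only C3 has enolisable hydrogen and only C2 a leaving group, so a single regioisomer can form.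

## Compound list

1 | dimethyl but-2-ynedioate (dimethyl acetylenedicarboxylate) | COC(=O)C#CC(=O)OC | starting material
2 | dimethyl 2-methoxybut-2-enedioate (E/Z mixture, not isolated) | COC(=O)C=C(OC)C(=O)OC | intermediate
3 | dimethyl 2,2-dimethoxybutanedioate | COC(=O)CC(OC)(OC)C(=O)OC | intermediate
4 | 4-ethynyl-1,2-dimethoxybenzene | C#Cc1ccc(OC)c(OC)c1 | starting material
5 | lithium (3,4-dimethoxyphenyl)acetylide (not isolated) | [Li]C#Cc1ccc(OC)c(OC)c1 | intermediate
6 | methyl 6-(3,4-dimethoxyphenyl)-3,3-dimethoxy-4-oxohex-5-ynoate | COC(=O)CC(OC)(OC)C(=O)C#Cc1ccc(OC)c(OC)c1 | intermediate
7 | 5-[(3,4-dimethoxyphenyl)ethynyl]-4,4-dimethoxyoxolan-2-ol (racemic mixture of diastereomers) | OC1CC(OC)(OC)C(C#Cc2ccc(OC)c(OC)c2)O1 | intermediate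
8 | 1-(3,4-dimethoxyphenyl)-4,4-dimethoxyocta-1,7-diyne-3,6-diol (racemic mixture of diastereomers) | C#CC(O)CC(OC)(OC)C(O)C#Cc1ccc(OC)c(OC)c1 | intermediate
9 | 1-(3,4-dimethoxyphenyl)-4,4-dimethoxyocta-1,7-diyne-3,6-dione | C#CC(=O)CC(OC)(OC)C(=O)C#Cc1ccc(OC)c(OC)c1 | intermediate
10 | 2-ethynyl-4,4,5,5-tetramethyl-1,3,2-dioxaborolane | C#CB1OC(C)(C)C(C)(C)O1 | starting material
11 | 8-(3,4-dimethoxyphenyl)-2,2-dimethoxy-6-(4,4,5,5-tetramethyl-1,3,2-dioxaborolan-2-yl)-2,3-dihydronaphthalene-1,4-dione | COc1ccc(-c2cc(B3OC(C)(C)C(C)(C)O3)cc3c2C(=O)C(OC)(OC)CC3=O)cc1OC | intermediate
12 | 8-(3,4-dimethoxyphenyl)-6-hydroxy-2,2-dimethoxy-2,3-dihydronaphthalene-1,4-dione | COc1ccc(-c2cc(O)cc3c2C(=O)C(OC)(OC)CC3=O)cc1OC | intermediate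
13 | 8-(3,4-dimethoxyphenyl)-2,2,6-trimethoxy-2,3-dihydronaphthalene-1,4-dione (not isolated) | COc1cc(-c2ccc(OC)c(OC)c2)c2c(c1)C(=O)CC(OC)(OC)C2=O | intermediate
14 | 8-(3,4-dimethoxyphenyl)-2,6-dimethoxynaphthalene-1,4-dione (CNP0128574.0) | COC1=CC(=O)c2cc(OC)cc(-c3ccc(OC)c(OC)c3)c2C1=O | target

## Step count and risks

Total step count: 8. Longest linear sequence: 8 steps (1 to 14; compounds 4 and 10 are purchased).

**Step 6 (key step).** Two things may go wrong. Self-condensation of the diynedione can compete with uptake of the electron-poor boryl alkyne. Control of the orientation of the inserting alkyne can be incomplete, so that some boron ends at C7. The fallback sets out from 9 and removes the orientation question. Cyclotrimerization of 9 with acetylene gas (1 atm) under Cp*RuCl(cod) should give 8-(3,4-dimethoxyphenyl)-2,2-dimethoxy-2,3-dihydronaphthalene-1,4-dione F1; the partner is symmetrical, small and readily inserted. Boron is then introduced by iridium-catalysed C–H borylation ([Ir(OMe)(cod)]2, 4,4'-di-tert-butyl-2,2'-bipyridine, B2pin2). This reaction is sterically governed and should select C6–H, the only aromatic C–H of F1 without an ortho substituent. The fallback comes back to the route at 11.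

**Step 2.** The acetylide may discriminate too little between the two ester carbonyls. The tetrahedral adduct may also collapse before the quench, which leads to a second addition. The fallback sets out from 3 and introduces C1 at the aldehyde level. One equivalent of iBu2AlH at −78 °C, delivered to the ester that can chelate aluminium through its α-methoxy groups, should give methyl 3,3-dimethoxy-4-oxobutanoate F2. Acetylide 5 adds to this aldehyde far faster than to any ester, and the alkoxide closes onto the remaining ester on warming to give 5-[(3,4-dimethoxyphenyl)ethynyl]-4,4-dimethoxyoxolan-2-one F3. Reduction of the lactone with iBu2AlH at −78 °C comes back to the route at 7.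

**Step 3.** Reduction at C4 may run past the aldehyde level to the primary alcohol, or the aryl alkyne may be hydroaluminated by the excess hydride. The fallback sets out from 6 and separates the two reductions. NaBH4 with CeCl3·7H2O in MeOH at low temperature (Luche reduction) should reduce only the ynone carbonyl and give methyl 6-(3,4-dimethoxyphenyl)-4-hydroxy-3,3-dimethoxyhex-5-ynoate F4. The established reduction of a γ-hydroxy ester to its lactol with iBu2AlH at −78 °C then comes back to the route at 7.

**Step 5.** The half-oxidised γ-hydroxy ynone may be intercepted as a cyclic hemiketal, which is not oxidised and can aromatise to a furan by loss of water and methanol. Methanol may also be lost early from the β-keto ketal, or the terminal ynone may decompose on handling. The fallback sets out from 3 and avoids any oxidation. N,O-dimethylhydroxylamine hydrochloride with iPrMgCl converts both esters to give N1,N4,2,2-tetramethoxy-N1,N4-dimethylbutanediamide F5. Acetylide 5 (1 equiv, −78 °C) is then added to the activated amide on the ketal carbon, followed by HC≡CMgBr (excess, 0 °C) to the other amide. Both chelated adducts persist until a cold acidic quench (aq. NaHSO4) releases the two ynones together. The fallback comes back to the route at 9.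

## Further compounds

F1 | step 6 | 8-(3,4-dimethoxyphenyl)-2,2-dimethoxy-2,3-dihydronaphthalene-1,4-dione | COc1ccc(-c2cccc3c2C(=O)C(OC)(OC)CC3=O)cc1OC
F2 | step 2 | methyl 3,3-dimethoxy-4-oxobutanoate | COC(=O)CC(OC)(OC)C=O
F3 | step 2 | 5-[(3,4-dimethoxyphenyl)ethynyl]-4,4-dimethoxyoxolan-2-one (racemic) | O=C1CC(OC)(OC)C(C#Cc2ccc(OC)c(OC)c2)O1
F4 | step 3 | methyl 6-(3,4-dimethoxyphenyl)-4-hydroxy-3,3-dimethoxyhex-5-ynoate (racemic) | COC(=O)CC(OC)(OC)C(O)C#Cc1ccc(OC)c(OC)c1
F5 | step 5 | N1,N4,2,2-tetramethoxy-N1,N4-dimethylbutanediamide | CON(C)C(=O)CC(OC)(OC)C(=O)N(C)OC
A1 | alternative 1 | 8-(4,5-dimethoxycyclohexa-1,4-dien-1-yl)-1,2,4,6-tetramethoxynaphthalene | COC1=C(OC)CC(c2cc(OC)cc3c(OC)cc(OC)c(OC)c23)=CC1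
A2 | alternative 1 | 8-ethynyl-1,2,4,6-tetramethoxynaphthalene | C#Cc1cc(OC)cc2c(OC)cc(OC)c(OC)c12
A3 | alternative 1 | 2,3-dimethoxybuta-1,3-diene | C=C(OC)C(=C)OC
A4 | alternative 2 | 8-(3,4-dimethoxyphenyl)-2-hydroxy-6-methoxynaphthalene-1,4-dione | O=C1C=C(O)C(=O)c2c1cc(OC)cc2-c1ccc(OC)c(OC)c1
A5 | alternative 2 | 1-[2-bromo-3-(3,4-dimethoxyphenyl)-5-methoxyphenyl]ethan-1-one | CC(=O)c1cc(OC)cc(-c2ccc(OC)c(OC)c2)c1Br
A6 | alternative 2 | dimethyl oxalate | COC(=O)C(=O)OC
A7 | alternative 3 | triisopropyl{[4-(3,4-dimethoxyphenyl)-5,6,8-trimethoxynaphthalen-2-yl]oxy}silane | COc1cc(OC)c2cc(O[Si](C(C)C)(C(C)C)C(C)C)cc(-c3ccc(OC)c(OC)c3)c2c1OC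
A8 | alternative 3 | triisopropyl[({2-[1-(3,4-dimethoxyphenyl)ethenyl]-3,4,6-trimethoxyphenyl}ethynyl)oxy]silane | C=C(c1ccc(OC)c(OC)c1)c1c(OC)c(OC)cc(OC)c1C#CO[Si](C(C)C)(C(C)C)C(C)C
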